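Seconds are the unit to think in here: the flasks below share one charge and one running time and differ in temperature, and you want the target each holds at the end.

common to all: substrate 0.63 M; partner 0.378 M; free catalyst 6.3 mM; time 50 s
- Saturday's: temperature 120 °C
- Tuesday's: temperature 150 °C
- Wednesday's: temperature 90 °C

    partner + free catalyst ⇌ catalyst intermediate A (K1 = 120 /M, k1 = 31 /M/s, Ea1 = 59.0 kJ/mol, ΔH1 = −90.0 kJ/mol)
    substrate + target → side product (k2 = 0.067 /M/s, Ea2 = 72.0 kJ/mol)
    substrate + catalyst intermediate A → catalyst intermediate B (k3 = 51 /M/s, Ea3 = 60.0 kJ/mol)
    catalyst intermediate C → free catalyst + target (k4 = 2.8 /s, Ea4 = 86.0 kJ/mol)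
    partner → decomposed reagent (k5 = 0.0026 /s, Ea5 = 118 kJ/mol)
    catalyst intermediate B ⇌ catalyst intermediate C (K6 = 1.3, k6 = 16 /s, Ea6 = 86.0 kJ/mol, ΔH6 = −30.0 kJ/mol)
    (constants at 90 °C)

- percent here means substrate units held: one side product counts as two
- at 90 °C the constants are as listed, elsewhere as the activation energies and enthalpies make them

- which flask leads in amount of target, in percent of the substrate charged ("all alike" within 1.5 percentage points) (Saturday's / Tuesday's / Wednesday's / all alike)
- how much target is there at the end, in percent of the substrate charged: Saturday's
- how much target is there at the end, in percent of the substrate charged: Tuesday's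
- how much target is there at the end, in percent of the substrate charged: Wednesday's

The target is not a safe end point, since substrate consumes it in substrate + target → side product (k2 = 0.067 /M/s, Ea2 = 72.0 kJ/mol), so my reckoning carries one quantity: the target's pseudo-first-order half-life against the full substrate charge, ln(2) over the rate constant of that step at the flask's temperature times the substrate charge. For Saturday's flask this is 2.66 s, for Wednesday's 16.4 s and for Tuesday's 0.558 s. Your 50 s then holds 18.8, 3.05 and 89.6 of them respectively. These counts are upper ones, as the half-life lengthens when substrate is used, and they give no percentage, since target is also being made. Still, I expect Wednesday's flask to lead, its half-life being longer than in the hotter flasks, and Tuesday's to keep next to nothing.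

The forecast names Wednesday's, with 29% of target there, 4.3% in Saturday's and 0% in Tuesday's, its grounds being that “the leftover substrate then eats the target during the remaining time”.

The simulation puts Wednesday's in the lead with 30.2% of target, against 5.45% in Saturday's and 0% in Tuesday's, so the forecast holds within its tolerance.

In Saturday's flask the target's half-life by its reaction with substrate stood at 3.9 s at 3.60 s, longer than the 2.66 s reckoned on the full charge and short against the 50 s. On the 8.96% of substrate left at the end, the same reckoning gives 29.7 s, and the target went from 11.4% at 25.0 s to 5.45% at 50.0 s.

For the repeat of Saturday's at 135 °C, the half-life on the full charge comes to 1.18 s, so the run holds 42.4 of them, more than Saturday's count, and less target should remain. That flask ends with 0.0850% of target and 82.2% of side product.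

The constants used here were drawn at random within sensible limits; the flask was simulated.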